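C-numbering used throughout (2,3-dihydro-1,4-benzodioxine): O1, C2 (methyl), C3 (trimethoxyphenyl), O4, C4a, C5 to C8, C8a; the enal sits on C6 and a methoxy group on C8. The enal is cut back by a Wittig two-carbon extension to the C6 aldehyde, and this to a C6 nitrile.
Key disconnection: the dioxane ring is opened at C2–C3 and at O1–C8a together. This is a formal [4+2] of acetaldehyde (C2, its methyl and O1) with an acyclic benzyl aryl ether that carries a silyl group on C3 and fluorine on C8a; silicon and fluorine leave together as PhMe2SiF.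
Enabling feature: C3 is at once benzylic to the electron-rich trimethoxyphenyl ring and bound to O4, so a C3–Si bond can be cleaved selectively by one-electron oxidation to a stabilised radical. C8a stands para to C6, so a nitrile on C6 makes a fluoride on C8a displaceable by O1.
The precursor comes from a Mitsunobu union (O4–C3) of a fluorophenol with an α-silyl carbinol. Both benzene rings are bought; the dioxane ring is the only ring made, in step 4, together with both stereocentres.

Key step: step 4

The sense of induction of the bis(oxazoline)–chromium catalyst is to be established on a first run.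

Step 1
Reactants: 1 4-fluoro-3-methoxybenzonitrile
Product: 3 4-fluoro-3-hydroxy-5-methoxybenzonitrile, via arylboronate 2 (not isolated)
Conditions: [Ir(OMe)(cod)]2 (1.5 mol %), dtbpy (3 mol %), B2pin2 (1.0 equiv), THF, 65 °C; volatiles removed; then KHSO5, acetone/H2O, 0 °C to rt
Reagents that add atoms: bis(pinacolato)diboron, CC1(C)OB(OC1(C)C)B1OC(C)(C)C(C)(C)O1 (boron stays only in 2); potassium peroxymonosulfate, [K+].[O-]S(=O)(=O)OO (the phenol oxygen)
Why: Sterically governed iridium-catalysed aromatic C–H borylation should favour C5, whose only substituted neighbour is the small, C–H-acidifying fluorine, over C6 (next to cyano) and C2 (between two substituents), and oxidation of the C–B bond then gives the phenol at the same position.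

Step 2
Reactants: 4 3,4,5-trimethoxybenzaldehyde
Product: 5 rac-[dimethyl(phenyl)silyl](3,4,5-trimethoxyphenyl)methanol
Conditions: PhMe2SiLi (1.1 equiv, stock solution in THF), THF, −78 °C; AcOH quench at −78 °C
Reagents that add atoms: dimethylphenylsilyllithium, [Li][Si](C)(C)c1ccccc1
Why: 1,2-Addition of a silyllithium to an aldehyde gives the α-hydroxysilane, the cold acidic quench protonating the lithium alkoxide before a Brook rearrangement can move silicon to oxygen; the carbinol is racemic, which does not matter because step 4 is stereoconvergent.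

Step 3
Reactants: 3 4-fluoro-3-hydroxy-5-methoxybenzonitrile, 5 rac-[dimethyl(phenyl)silyl](3,4,5-trimethoxyphenyl)methanol
Product: 6 rac-3-{[dimethyl(phenyl)silyl](3,4,5-trimethoxyphenyl)methoxy}-4-fluoro-5-methoxybenzonitrile
Conditions: PPh3 (1.3 equiv), DIAD (1.3 equiv), THF, 0 °C to rt
Reagents that add atoms: none
Why: In this Mitsunobu etherification the acidic ortho-fluorophenol should displace the oxyphosphonium of the secondary benzylic α-silyl carbinol, which forms the O4–C3 bond without base and therefore without Brook rearrangement.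

Step 4
Reactants: 6 rac-3-{[dimethyl(phenyl)silyl](3,4,5-trimethoxyphenyl)methoxy}-4-fluoro-5-methoxybenzonitrile, 7 acetaldehyde
Product: 9 (2R,3R)-8-methoxy-2-methyl-3-(3,4,5-trimethoxyphenyl)-2,3-dihydro-1,4-benzodioxine-6-carbonitrile, via silyl ether 8 (not isolated)
Conditions: 7 (5 equiv), CrCl2 (10 mol %), inda-BOX [2,2'-(propane-2,2-diyl)bis(3a,8a-dihydro-8H-indeno[1,2-d]oxazole)] (12 mol %, whichever enantiomer leads to (2R,3R)-9), 4CzIPN (2,4,5,6-tetra(carbazol-9-yl)isophthalonitrile, 2 mol %), DMF, 450 nm LEDs, 15 °C, sealed vial; then N2 sparge to remove 7, CsF (30 mol %), 60 °C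
Reagents that add atoms: none
Why: Proposed new method: the excited photocatalyst oxidises the trimethoxyphenyl ring of 6, the benzylic C–Si bond of the radical cation breaks (silyl to chloride or DMF), the α-aryloxybenzyl radical is captured by divalent chromium and the trivalent benzylchromium adds to acetaldehyde (C2–C3 bond), after which silyl transfer to the chromium alkoxide gives 8 and the reduced photocatalyst returns chromium to the divalent state, so that no external oxidant or reductant is needed. Fluoride then frees the alkoxide of 8, which closes the dioxane ring by intramolecular SNAr at the fluorine-bearing carbon (O1–C8a bond, 6-exo-trig attack through a Meisenheimer complex stabilised by the para nitrile) and releases the fluoride that desilylates the next molecule, the only co-product being PhMe2SiF. The closest known reaction types are the chromium/photoredox addition of α-silylamines to aldehydes, ligand-controlled asymmetric Nozaki–Hiyama–Kishi-type additions with bis(oxazoline)–chromium catalysts and alkoxide SNAr closures onto 4-fluorobenzonitriles; new are the α-aryloxybenzylsilane as radical source and the coupling of both events in one flask. Both stereocentres are set in the carbonyl addition within the chiral bis(oxazoline)–chromium complex: the planar radical erases the configuration of racemic 6 (stereoconvergence), the ligand selects the acetaldehyde face (2R in 9) and the threo (1R,2R) relation in 8 is expected from a compact four-centre transition state in which the aldehyde methyl avoids the trimethoxyphenyl group, while the SNAr step breaks no bond at either centre and so turns threo-8 into trans-9. The step needs oxidation at the silyl-bearing benzyl unit only (it is the most electron-rich arene and its C–Si bond overlaps with the π system), addition to the aldehyde and not to the nitrile (secured by the chemoselectivity of organochromium reagents) and ring closure at one carbon only (secured by the single fluoride placed para to the nitrile).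

Step 5
Reactants: 9 (2R,3R)-8-methoxy-2-methyl-3-(3,4,5-trimethoxyphenyl)-2,3-dihydro-1,4-benzodioxine-6-carbonitrile
Product: 10 (2R,3R)-8-methoxy-2-methyl-3-(3,4,5-trimethoxyphenyl)-2,3-dihydro-1,4-benzodioxine-6-carbaldehyde
Conditions: iBu2AlH (1.3 equiv), toluene/CH2Cl2, −78 °C; then 1 M HCl, 0 °C
Reagents that add atoms: water, O
Why: Partial reduction of an aryl nitrile with iBu2AlH stops after one hydride transfer at low temperature and hydrolytic work-up delivers the aldehyde (nitrile-to-aldehyde reduction), neither ether stereocentre being acidic or labile under these conditions.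

Step 6
Reactants: 10 (2R,3R)-8-methoxy-2-methyl-3-(3,4,5-trimethoxyphenyl)-2,3-dihydro-1,4-benzodioxine-6-carbaldehyde
Product: 11 (2E)-3-[(2R,3R)-8-methoxy-2-methyl-3-(3,4,5-trimethoxyphenyl)-2,3-dihydro-1,4-benzodioxin-6-yl]prop-2-enal
Conditions: Ph3P=CHCHO (1.3 equiv), toluene, 80 °C
Reagents that add atoms: (triphenylphosphoranylidene)acetaldehyde, O=CC=P(c1ccccc1)(c1ccccc1)c1ccccc1
Why: Wittig olefination with the stabilised formylmethylene ylide should give the (E)-enal and leaves the two ring stereocentres untouched.

Compound list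
1 | 4-fluoro-3-methoxybenzonitrile | N#Cc1ccc(F)c(OC)c1 | starting material
2 | 4-fluoro-3-methoxy-5-(4,4,5,5-tetramethyl-1,3,2-dioxaborolan-2-yl)benzonitrile | N#Cc1cc(OC)c(F)c(B2OC(C)(C)C(C)(C)O2)c1 | intermediate
3 | 4-fluoro-3-hydroxy-5-methoxybenzonitrile | N#Cc1cc(O)c(F)c(OC)c1 | intermediate
4 | 3,4,5-trimethoxybenzaldehyde | COc1cc(C=O)cc(OC)c1OC | starting material
5 | rac-[dimethyl(phenyl)silyl](3,4,5-trimethoxyphenyl)methanol | COc1cc(C(O)[Si](C)(C)c2ccccc2)cc(OC)c1OC | intermediate
6 | rac-3-{[dimethyl(phenyl)silyl](3,4,5-trimethoxyphenyl)methoxy}-4-fluoro-5-methoxybenzonitrile | COc1cc(C(Oc2cc(C#N)cc(OC)c2F)[Si](C)(C)c2ccccc2)cc(OC)c1OC | intermediate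
7 | acetaldehyde | CC=O | starting material
8 | 3-{[(1R,2R)-2-{[dimethyl(phenyl)silyl]oxy}-1-(3,4,5-trimethoxyphenyl)propyl]oxy}-4-fluoro-5-methoxybenzonitrile | COc1cc([C@@H](Oc2cc(C#N)cc(OC)c2F)[C@@H](C)O[Si](C)(C)c2ccccc2)cc(OC)c1OC | intermediate
9 | (2R,3R)-8-methoxy-2-methyl-3-(3,4,5-trimethoxyphenyl)-2,3-dihydro-1,4-benzodioxine-6-carbonitrile | COc1cc([C@H]2Oc3cc(C#N)cc(OC)c3O[C@@H]2C)cc(OC)c1OC | intermediate
10 | (2R,3R)-8-methoxy-2-methyl-3-(3,4,5-trimethoxyphenyl)-2,3-dihydro-1,4-benzodioxine-6-carbaldehyde | COc1cc([C@H]2Oc3cc(C=O)cc(OC)c3O[C@@H]2C)cc(OC)c1OC | intermediate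
11 | (2E)-3-[(2R,3R)-8-methoxy-2-methyl-3-(3,4,5-trimethoxyphenyl)-2,3-dihydro-1,4-benzodioxin-6-yl]prop-2-enal | COc1cc([C@H]2Oc3cc(/C=C/C=O)cc(OC)c3O[C@@H]2C)cc(OC)c1OC | target

Total step count: 6. Longest linear sequence: 5 steps (steps 1, 3, 4, 5, 6 from 1, or steps 2, 3, 4, 5, 6 from 4).

Steps most likely to fail

Step 4. The benzylic radical may be lost to dimerisation or to reduction and protonation before chromium captures it. The carbonyl addition may proceed with poor control of the acetaldehyde face or of the threo/erythro relation. The fluoride relay may stall. The fallback uses known chemistry and sets C2 by a catalyst-controlled ketone reduction. It sets out from phenol 3, which is alkylated (K2CO3, acetone, rt) with 1-bromo-1-(3,4,5-trimethoxyphenyl)propan-2-one F1 (from commercial 1-(3,4,5-trimethoxyphenyl)propan-2-one and Br2 in AcOH) to give rac-3-{[2-oxo-1-(3,4,5-trimethoxyphenyl)propyl]oxy}-4-fluoro-5-methoxybenzonitrile F2. Asymmetric transfer hydrogenation under dynamic kinetic resolution (RuCl(p-cymene)(TsDPEN), HCO2H/Et3N, catalyst antipode chosen for 2R) follows; the α-aryl-α-aryloxy centre racemises through the enol, and by analogy with the reduction of benzoin the threo alcohol 3-{[(1R,2R)-2-hydroxy-1-(3,4,5-trimethoxyphenyl)propyl]oxy}-4-fluoro-5-methoxybenzonitrile F3 should result. KOtBu in THF (0 °C to rt) then closes the ring by SNAr, and the sequence comes back to the route at 9.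

Step 3. Displacement at the hindered, silyl-bearing carbinol carbon may be slow, so that alkylation of the hydrazide anion or ionisation of the activated alcohol competes with ether formation. The fallback sets out from 5. Appel bromination (CBr4, PPh3, CH2Cl2, 0 °C) gives [bromo(3,4,5-trimethoxyphenyl)methyl]dimethyl(phenyl)silane F4, which alkylates the potassium salt of 3 (K2CO3, DMF, rt; Williamson ether synthesis) and comes back to the route at 6.

Step 6. The electron-rich aldehyde may react slowly, and the product enal, itself an aldehyde, may be olefinated a second time (chain extension to the dienal). The fallback sets out from 10. Horner–Wadsworth–Emmons olefination ((EtO)2P(O)CH2CO2Et, NaH, THF, 0 °C) gives ethyl (2E)-3-[(2R,3R)-8-methoxy-2-methyl-3-(3,4,5-trimethoxyphenyl)-2,3-dihydro-1,4-benzodioxin-6-yl]prop-2-enoate F5. Reduction with iBu2AlH (CH2Cl2, −78 °C) gives (2E)-3-[(2R,3R)-8-methoxy-2-methyl-3-(3,4,5-trimethoxyphenyl)-2,3-dihydro-1,4-benzodioxin-6-yl]prop-2-en-1-ol F6, and MnO2 (CH2Cl2, rt) oxidises the allylic alcohol, which comes back to the route at 11.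

Further compounds
F1 | step 4 | 1-bromo-1-(3,4,5-trimethoxyphenyl)propan-2-one | COc1cc(C(Br)C(C)=O)cc(OC)c1OC
F2 | step 4 | rac-3-{[2-oxo-1-(3,4,5-trimethoxyphenyl)propyl]oxy}-4-fluoro-5-methoxybenzonitrile | COc1cc(C(Oc2cc(C#N)cc(OC)c2F)C(C)=O)cc(OC)c1OC
F3 | step 4 | 3-{[(1R,2R)-2-hydroxy-1-(3,4,5-trimethoxyphenyl)propyl]oxy}-4-fluoro-5-methoxybenzonitrile | COc1cc([C@@H](Oc2cc(C#N)cc(OC)c2F)[C@@H](C)O)cc(OC)c1OC
F4 | step 3 | [bromo(3,4,5-trimethoxyphenyl)methyl]dimethyl(phenyl)silane | COc1cc(C(Br)[Si](C)(C)c2ccccc2)cc(OC)c1OC
F5 | step 6 | ethyl (2E)-3-[(2R,3R)-8-methoxy-2-methyl-3-(3,4,5-trimethoxyphenyl)-2,3-dihydro-1,4-benzodioxin-6-yl]prop-2-enoate | COc1cc([C@H]2Oc3cc(/C=C/C(=O)OCC)cc(OC)c3O[C@@H]2C)cc(OC)c1OC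
F6 | step 6 | (2E)-3-[(2R,3R)-8-methoxy-2-methyl-3-(3,4,5-trimethoxyphenyl)-2,3-dihydro-1,4-benzodioxin-6-yl]prop-2-en-1-ol | COc1cc([C@H]2Oc3cc(/C=C/CO)cc(OC)c3O[C@@H]2C)cc(OC)c1OC
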